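**Strategy**

1. Cuts: first the C6–O ester bond, which releases (2E,4E,6E)-octa-2,4,6-trienoic acid (itself cut at C2=C3 into a six-carbon aldehyde and a two-carbon phosphonate). Then, with C11 lowered to a silyl-protected alcohol, the C6–O and C9–O bonds are cut together as a retro-[4+2] loss of O2 from a ring B 6,8-diene.
2. Enabling feature: in ring B the acyloxy oxygen on C6 and the hydroxyl on C9 sit on the same (α) face, on the two allylic carbons flanking C7=C8 and anti to the C10 methyl. This cis-2-ene-1,4-dioxy unit is what remains when the O–O bond of a 6α,9α-epidioxide is reduced.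
3. Forward: (+)-sclareolide supplies rings A and B. Its lactone carbonyl carbon is excised (hydroxylation, reduction, glycol cleavage), and the β-hydroxy aldehyde is dehydrated to the C8=C9 enal, dehydrogenated to the 6,8-dienal, reduced and silylated.
4. Ring events: the only ring made is the dioxygen bridge across ring B, closed by singlet oxygen and opened again one step later. The trienoyl chain is then joined through O6, and C11 is unmasked and oxidised last.
5. Stereochemistry: C5 and C10 come from sclareolide and are never touched. C6 and C9 are set together by suprafacial α-face addition of O2. Two E double bonds come from sorbaldehyde and the third from an E-selective Horner–Wadsworth–Emmons reaction.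

Key step: step 9

Remark: drimane numbering is used (C11 on C9, C12 the methyl on C8; the lactone carbonyl carbon of sclareolide is called C1′). The C11 carbinol configuration of the hydroxylated lactone and the triol, and the enol ether geometry of the silyl dienol ether, are drawn as the expected isomers; each is erased within two steps, so either isomer serves.

**Route**

Step 1
Reactants: 1 (+)-sclareolide (8α,1′-lactone of the homodrimane acid; 5α-H, 9α-H, 10β-methyl, 8β-methyl)
Product: 2 11-hydroxysclareolide (hydroxyl on the lactone carbon C11 next to the carbonyl, cis to H-9)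
Conditions: KN(SiMe3)2, THF, −78 °C; 2-(phenylsulfonyl)-3-phenyloxaziridine, −78 °C; AcOH quench
Reagents that add atoms: 2-(phenylsulfonyl)-3-phenyloxaziridine, O=S(=O)(N1OC1c1ccccc1)c1ccccc1
Why: Davis α-hydroxylation of the potassium lactone enolate, in which the oxaziridine oxygen should reach C11 from the α face, away from the axial methyl groups on C8 and C10; the new carbinol centre is erased again in step 3.

Step 2
Reactants: 2 11-hydroxysclareolide
Product: 3 11-(hydroxymethyl)drimane-8α,11-diol (8α-hydroxydrimane whose C11 carries OH and CH2OH)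
Conditions: LiAlH4, THF, 0 °C to rt; then H2O, aq. NaOH
Reagents that add atoms: none
Why: LiAlH4 reduction of a lactone to a diol, which takes C1′ to the primary alcohol and frees the tertiary 8α-hydroxyl without touching any stereocentre.

Step 3
Reactants: 3 11-(hydroxymethyl)drimane-8α,11-diol
Product: 4 8α-hydroxydriman-11-al (9β-formyl, 9α-H)
Conditions: NaIO4, THF/H2O, 0 °C to rt
Reagents that add atoms: none
Why: Malaprade glycol cleavage through the cyclic periodate ester of the only vicinal diol should remove C1′ as formaldehyde and leave C11 as the aldehyde, while the 8-hydroxyl (1,3 to the C11 hydroxyl) cannot form that ester and C9 is not epimerised in the neutral medium.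

Step 4
Reactants: 4 8α-hydroxydriman-11-al
Product: 6 drim-8-en-11-al, via tertiary mesylate 5 (not isolated)
Conditions: MsCl, Et3N, CH2Cl2, 0 °C to rt; then DBU (cat.), rt
Reagents that add atoms: methanesulfonyl chloride, CS(=O)(=O)Cl (its atoms are held only in intermediate 5 and leave again as methanesulfonate)
Why: aldol-type dehydration, in which sulfene-mediated mesylation of the tertiary 8-hydroxyl is followed by β-elimination of methanesulfonate with the acidic C9 hydrogen (E1cB through the aldehyde enolate), and the amidine base holds the double bond in the conjugated tetrasubstituted C8=C9 position, deliberately deleting the C8 and C9 stereocentres.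

Step 5
Reactants: 6 drim-8-en-11-al
Product: 7 11-(tert-butyldimethylsilyloxy)drima-7,9(11)-diene (extended silyl dienol ether, endocyclic C7=C8 and exocyclic C9=C11–OSi)
Conditions: TBSOTf, Et3N, CH2Cl2, 0 °C to rt
Reagents that add atoms: tert-butyldimethylsilyl trifluoromethanesulfonate, CC(C)(C)[Si](C)(C)OS(=O)(=O)C(F)(F)F
Why: soft enolisation of the enal (vinylogous silyl enol ether formation), in which O-silylation gives a silyloxyallyl cation that loses a γ-proton reversibly, so the more substituted endocyclic C7=C8 isomer should accumulate, whereas the cross-conjugated C12-methylene isomer has no productive path in step 6.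

Step 6
Reactants: 7 11-(tert-butyldimethylsilyloxy)drima-7,9(11)-diene
Product: 8 drima-6,8-dien-11-al (bicyclic analogue of safranal)
Conditions: Pd(OAc)2 (1.1 equiv), MeCN, rt, dark
Reagents that add atoms: none
Why: Saegusa–Ito oxidation, in which divalent palladium attacks the dienol ether to give an oxa-π-allyl complex spanning C9–C8–C7 where only C6 carries β-hydrogens, so syn β-hydride elimination should install C6=C7 in conjugation, and with no base present H-5 is not exchanged.

Step 7
Reactants: 8 drima-6,8-dien-11-al
Product: 9 drima-6,8-dien-11-ol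
Conditions: i-Bu2AlH, CH2Cl2, −78 °C; aq. KNaC4H4O6 work-up
Reagents that add atoms: none
Why: 1,2-hydride reduction of the hindered conjugated aldehyde with i-Bu2AlH at low temperature, which leaves the diene and C5 untouched.

Step 8
Reactants: 9 drima-6,8-dien-11-ol
Product: 10 11-(tert-butyldimethylsilyloxy)drima-6,8-diene
Conditions: TBSCl, imidazole, DMF, 0 °C to rt
Reagents that add atoms: tert-butyldimethylsilyl chloride, CC(C)(C)[Si](C)(C)Cl
Why: imidazole-promoted silylation of the primary allylic alcohol, which removes the last electron-withdrawing group from the diene, masks C11 and later leaves only the two ring hydroxyls to be told apart.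

Step 9
Reactants: 10 11-(tert-butyldimethylsilyloxy)drima-6,8-diene
Product: 11 11-(tert-butyldimethylsilyloxy)-6α,9α-epidioxydrim-7-ene
Conditions: O2, meso-tetraphenylporphyrin (cat.), visible light, CH2Cl2, −40 °C
Reagents that add atoms: dioxygen, O=O
Why: Photosensitised singlet oxygen should add to the ring-locked s-cis diene C6=C7–C8=C9 in a concerted suprafacial [4+2] cycloaddition, the closest known reaction being the photooxygenation of ergosterol-type homoannular dienes flanked by an angular methyl to their epidioxides. The one ring formed, the 1,2-dioxane of a 2,3-dioxabicyclo[2.2.2]oct-5-ene, closes in the [4+2] cycloaddition mode through the C6–O and C9–O bonds while the double bond moves to C7=C8. C6 and C9 are set together because both oxygens must enter on one face, and that face should be α because the axial C10 methyl next to C9 and the axial β-methyl on C4 (1,3 to C6) shield the β face. The step needs α-face selectivity and cycloaddition in preference to the ene reaction of the tetrasubstituted C8=C9 bond; the cisoid geometry, the electron-rich carbonyl-free diene, the low temperature and the aprotic solvent favour the cycloaddition. C5 and C10 are not involved and keep the trans ring fusion.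

Step 10
Reactants: 11 11-(tert-butyldimethylsilyloxy)-6α,9α-epidioxydrim-7-ene
Product: 12 11-(tert-butyldimethylsilyloxy)drim-7-ene-6α,9α-diol
Conditions: thiourea, MeOH (trace H2O), 0 °C to rt
Reagents that add atoms: none
Why: thiourea reduction of the peroxide O–O bond to the cis-2-ene-1,4-diol breaks no C–O bond, so C6 and C9 keep their α oxygens, and the base-free medium avoids Kornblum–DeLaMare isomerisation to the 6-ketone.

Step 11
Reactants: 13 (2E,4E)-hexa-2,4-dienal (sorbaldehyde), 14 triethyl phosphonoacetate
Product: 15 ethyl (2E,4E,6E)-octa-2,4,6-trienoate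
Conditions: NaH, THF, 0 °C to rt
Reagents that add atoms: none
Why: Horner–Wadsworth–Emmons olefination with a stabilised phosphonate anion, which should give the new C2=C3 bond E under thermodynamic control of the oxaphosphetane while the two existing E bonds are carried through.

Step 12
Reactants: 15 ethyl (2E,4E,6E)-octa-2,4,6-trienoate
Product: 16 (2E,4E,6E)-octa-2,4,6-trienoic acid
Conditions: LiOH, THF/MeOH/H2O, rt, dark; then aq. HCl to pH 3
Reagents that add atoms: lithium hydroxide, [Li+].[OH-] (supplies the second carboxyl oxygen)
Why: saponification by acyl–oxygen cleavage, run in the dark so that the all-E triene is not isomerised.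

Step 13
Reactants: 12 11-(tert-butyldimethylsilyloxy)drim-7-ene-6α,9α-diol, 16 (2E,4E,6E)-octa-2,4,6-trienoic acid
Product: 18 11-(tert-butyldimethylsilyloxy)-9α-hydroxydrim-7-en-6α-yl (2E,4E,6E)-octa-2,4,6-trienoate, via mixed anhydride 17 (not isolated)
Conditions: 2,4,6-Cl3C6H2COCl, Et3N, THF, rt; then 12, DMAP, toluene, rt, dark
Reagents that add atoms: 2,4,6-trichlorobenzoyl chloride, O=C(Cl)c1c(Cl)cc(Cl)cc1Cl (its aroyl group is held only in intermediate 17 and leaves again as the acid)
Why: Yamaguchi esterification, in which DMAP transfers the trienoyl group of the mixed anhydride to the secondary, pseudo-equatorial allylic 6α-hydroxyl, while the tertiary 9-hydroxyl between two fully substituted carbons should stay unacylated, so no further protecting group is needed.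

Step 14
Reactants: 18 11-(tert-butyldimethylsilyloxy)-9α-hydroxydrim-7-en-6α-yl (2E,4E,6E)-octa-2,4,6-trienoate
Product: 19 9α,11-dihydroxydrim-7-en-6α-yl (2E,4E,6E)-octa-2,4,6-trienoate
Conditions: HF·pyridine, pyridine, THF, 0 °C to rt
Reagents that add atoms: none
Why: fluoride-driven desilylation of the primary silyl ether, buffered with pyridine so that the allylic ester and the tertiary allylic alcohol are neither ionised nor induced to migrate.

Step 15
Reactants: 19 9α,11-dihydroxydrim-7-en-6α-yl (2E,4E,6E)-octa-2,4,6-trienoate
Product: 20 9α-hydroxy-11-oxodrim-7-en-6α-yl (2E,4E,6E)-octa-2,4,6-trienoate (target CNP0223516.2)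
Conditions: IBX, DMSO, rt
Reagents that add atoms: none
Why: IBX oxidation (a pentavalent iodine reagent) of the primary alcohol, chosen because it takes 1,2-diols to α-hydroxy carbonyl compounds without C–C cleavage, cannot oxidise the tertiary 9-hydroxyl, and works without base, so that α-ketol rearrangement and ester loss are avoided.

**Compound list**

1 | (+)-sclareolide | C1C[C@@]3(C)OC(=O)C[C@@H]3[C@@]2(C)CCCC(C)(C)[C@H]12 | starting material
2 | 11-hydroxysclareolide (OH cis to H-9) | C1C[C@@]3(C)OC(=O)[C@@H](O)[C@@H]3[C@@]2(C)CCCC(C)(C)[C@H]12 | intermediate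
3 | 11-(hydroxymethyl)drimane-8α,11-diol | C1C[C@@](C)(O)[C@H]([C@H](O)CO)[C@@]2(C)CCCC(C)(C)[C@H]12 | intermediate
4 | 8α-hydroxydriman-11-al | C1C[C@@](C)(O)[C@H](C=O)[C@@]2(C)CCCC(C)(C)[C@H]12 | intermediate
5 | 8α-(methanesulfonyloxy)driman-11-al | C1C[C@@](C)(OS(C)(=O)=O)[C@H](C=O)[C@@]2(C)CCCC(C)(C)[C@H]12 | intermediate (not isolated)
6 | drim-8-en-11-al | C1CC(C)=C(C=O)[C@@]2(C)CCCC(C)(C)[C@H]12 | intermediate
7 | 11-(tert-butyldimethylsilyloxy)drima-7,9(11)-diene (silyloxy group turned toward C8) | C1C=C(C)/C(=C\O[Si](C)(C)C(C)(C)C)[C@@]2(C)CCCC(C)(C)[C@H]12 | intermediate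
8 | drima-6,8-dien-11-al | C1=CC(C)=C(C=O)[C@@]2(C)CCCC(C)(C)[C@H]12 | intermediate
9 | drima-6,8-dien-11-ol | C1=CC(C)=C(CO)[C@@]2(C)CCCC(C)(C)[C@H]12 | intermediate
10 | 11-(tert-butyldimethylsilyloxy)drima-6,8-diene | C1=CC(C)=C(CO[Si](C)(C)C(C)(C)C)[C@@]2(C)CCCC(C)(C)[C@H]12 | intermediate
11 | 11-(tert-butyldimethylsilyloxy)-6α,9α-epidioxydrim-7-ene | O3[C@H]1C=C(C)[C@@](CO[Si](C)(C)C(C)(C)C)(O3)[C@@]2(C)CCCC(C)(C)[C@H]12 | intermediate
12 | 11-(tert-butyldimethylsilyloxy)drim-7-ene-6α,9α-diol | O[C@H]1C=C(C)[C@](O)(CO[Si](C)(C)C(C)(C)C)[C@@]2(C)CCCC(C)(C)[C@H]12 | intermediate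
13 | (2E,4E)-hexa-2,4-dienal | C/C=C/C=C/C=O | starting material
14 | triethyl phosphonoacetate | CCOC(=O)CP(=O)(OCC)OCC | starting material
15 | ethyl (2E,4E,6E)-octa-2,4,6-trienoate | C/C=C/C=C/C=C/C(=O)OCC | intermediate
16 | (2E,4E,6E)-octa-2,4,6-trienoic acid | C/C=C/C=C/C=C/C(=O)O | intermediate
17 | (2E,4E,6E)-octa-2,4,6-trienoic 2,4,6-trichlorobenzoic anhydride | C/C=C/C=C/C=C/C(=O)OC(=O)c1c(Cl)cc(Cl)cc1Cl | intermediate (not isolated)
18 | 11-(tert-butyldimethylsilyloxy)-9α-hydroxydrim-7-en-6α-yl (2E,4E,6E)-octa-2,4,6-trienoate | C/C=C/C=C/C=C/C(=O)O[C@H]1C=C(C)[C@](O)(CO[Si](C)(C)C(C)(C)C)[C@@]2(C)CCCC(C)(C)[C@H]12 | intermediate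
19 | 9α,11-dihydroxydrim-7-en-6α-yl (2E,4E,6E)-octa-2,4,6-trienoate | C/C=C/C=C/C=C/C(=O)O[C@H]1C=C(C)[C@](O)(CO)[C@@]2(C)CCCC(C)(C)[C@H]12 | intermediate
20 | 9α-hydroxy-11-oxodrim-7-en-6α-yl (2E,4E,6E)-octa-2,4,6-trienoate | C/C=C/C=C/C=C/C(=O)O[C@H]1C=C(C)[C@](O)(C=O)[C@@]2(C)CCCC(C)(C)[C@H]12 | target

**Step count and risks**

Total step count: 15.
Longest linear sequence: 13 steps (from 1 to 20 through steps 1–10 and 13–15); the acid branch takes 2 steps (11 and 12).

Steps most likely to fail:

Step 9 (key step). The ene-type hydroperoxidation of the tetrasubstituted C8=C9 bond may overtake the cycloaddition, because the bicyclic peroxide must carry ring A trans-fused on its two-carbon bridge and the transition state is twist-strained; face selectivity may also erode. The fallback sets out from 10 and returns at 18, introducing the two oxygens one after the other. Epoxidation of the more electron-rich tetrasubstituted C8=C9 bond of 10 with dimethyldioxirane (acetone, −20 °C) from the open α face should give the vinyl epoxide 11-(tert-butyldimethylsilyloxy)-8α,9α-epoxydrim-6-ene F1. A Pd(PPh3)4-catalysed 1,4-opening of F1 with acid 16 (THF, rt; Tsuji–Trost reaction of a vinyl epoxide) should then ionise the allylic C8–O bond with inversion at zerovalent palladium and deliver the carboxylate to C6 anti to the metal, that is cis to the C9 alkoxide. This would give 18 directly and bypass 11 and 12.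

Step 6. β-Hydride elimination may not set in, either because palladation of the hindered dienol ether is slow or because the enolisation of step 5 has partly gone toward the C12 methyl; acid formed in the reaction could also exchange H-5 through the trienol. The fallback sets out from 6 and returns at 10, building C6=C7 from a C7 ketone instead. Reduction of 6 with i-Bu2AlH should give drim-8-en-11-ol F2, and TBSCl/imidazole its silyl ether 11-(tert-butyldimethylsilyloxy)drim-8-ene F3. Allylic oxidation of the ring methylene with CrO3 and 3,5-dimethylpyrazole (CH2Cl2, −20 °C) should give the enone 11-(tert-butyldimethylsilyloxy)drim-8-en-7-one F4. Kinetic enolisation at C6 with KN(SiMe3)2 (THF, −78 °C) and trapping with N-phenylbis(trifluoromethanesulfonimide) should give the dienyl triflate 11-(tert-butyldimethylsilyloxy)drima-6,8-dien-7-yl trifluoromethanesulfonate F5. Reduction of F5 with Pd(OAc)2, PPh3, Bu3N and HCO2H (DMF, 60 °C) should then give diene 10.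

Step 13. Acylation of the 6α-hydroxyl next to the C4 gem-dimethyl group may be slow, so that isomerisation of the activated trienoate or conjugate addition of DMAP to it competes. The fallback sets out from 12 and returns at 18, building the chain on the ring ester. Acylation of 12 with the small diethylphosphonoacetic acid (N,N′-dicyclohexylcarbodiimide, DMAP cat., CH2Cl2) should give 11-(tert-butyldimethylsilyloxy)-9α-hydroxydrim-7-en-6α-yl 2-(diethoxyphosphoryl)acetate F6. A Masamune–Roush Horner–Wadsworth–Emmons reaction of F6 with sorbaldehyde 13 (LiCl, i-Pr2NEt, MeCN, rt) should then form the E-configured C2=C3 bond in place and give 18.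

**Further compounds**

F1 | step 9 | 11-(tert-butyldimethylsilyloxy)-8α,9α-epoxydrim-6-ene | C1=C[C@@]3(C)O[C@@]3(CO[Si](C)(C)C(C)(C)C)[C@@]2(C)CCCC(C)(C)[C@H]12
F2 | step 6 | drim-8-en-11-ol | C1CC(C)=C(CO)[C@@]2(C)CCCC(C)(C)[C@H]12
F3 | step 6 | 11-(tert-butyldimethylsilyloxy)drim-8-ene | C1CC(C)=C(CO[Si](C)(C)C(C)(C)C)[C@@]2(C)CCCC(C)(C)[C@H]12
F4 | step 6 | 11-(tert-butyldimethylsilyloxy)drim-8-en-7-one | C1C(=O)C(C)=C(CO[Si](C)(C)C(C)(C)C)[C@@]2(C)CCCC(C)(C)[C@H]12
F5 | step 6 | 11-(tert-butyldimethylsilyloxy)drima-6,8-dien-7-yl trifluoromethanesulfonate | C1=C(OS(=O)(=O)C(F)(F)F)C(C)=C(CO[Si](C)(C)C(C)(C)C)[C@@]2(C)CCCC(C)(C)[C@H]12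
F6 | step 13 | 11-(tert-butyldimethylsilyloxy)-9α-hydroxydrim-7-en-6α-yl 2-(diethoxyphosphoryl)acetate | CCOP(=O)(OCC)CC(=O)O[C@H]1C=C(C)[C@](O)(CO[Si](C)(C)C(C)(C)C)[C@@]2(C)CCCC(C)(C)[C@H]12
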